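## Structural features

CNP0287617.1 (34, C22H22O4) is pentacyclic. Atom numbers follow the target SMILES; ring A is the cyclopentanone C4–C5–C6–C7–C9, ring B the cyclohexanone C6–C7–C9–C10–C11–C13, ring C the cyclohexene C6–C13–C14–C15–C17–C18, and ring D the five-membered ring C6–C13–C26–C19–C18 that carries the hydroquinone. Rings A and B form a bicyclo[3.2.1]octanedione (bridgeheads C6 and C9, one-carbon bridge C7=O), rings C and D form a benzo-fused bicyclo[3.2.1]octadiene (bridgeheads C13 and C18, one-carbon bridge C6), and the two bicycles share the bond C6–C13, both ends of which are quaternary. The five stereocentres C4, C6, C9, C13 and C18 are contiguous, but bridging leaves only two relative choices open: which flank of C6 lies over the arene (C7 does, C5 lies over the C14–C15=C17 bridge) and the exo position of the isopropenyl group on C4 (on the side of C7, away from C10–C11). Fragile groups are the free hydroquinone (air, base), the 1,1-disubstituted and the trisubstituted alkene (acid, hydrogenation), and three carbonyl-level carbons of different hindrance that must be told apart. The real difficulty is the congested C6–C13 bond, with the two carbocycles that meet at it, set correctly against the remote C18. The key step uses the fact that the seven-membered periphery C6–C5–C4–C9–C10–C11–C13, bridged by C7, is the sum of a cyclopentadienone ketal (C6=C5–C4=C9 with C7) and a three-carbon oxyallyl unit (C13–C11–C10), with C13, tertiary and benzylic, as the natural cationic terminus held next to C6 through C18.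

## Logic of the disconnections

34 ⇒ 32. The two phenolic O–H bonds are traced back to O–CH3 bonds. A free hydroquinone would not survive organolithium, enolate or oxidative steps, and the ether oxygens also direct the first lithiation and stabilise the cation later. The forward step must leave two alkenes and two ketones alone.

32 ⇒ 31. The C2=C1 double bond is cut to a C2=O group. An acetyl group is what lets C4 be corrected by enolisation, and the last carbon then arrives by a one-carbon olefination. The forward step must distinguish the methyl ketone from the C7 and C11 ketones.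

31 ⇒ 29 ⇒ 28. The C4–H and C5–H bonds are removed (C4=C5 enone) and the C7 carbonyl is returned to its dimethyl ketal. C4 is the one stereocentre not fixed by bridging, and an enolisable acetyl group lets it settle exo. The ketal comes off first so that the exo face of ring A is free. The reduction must be conjugate and must spare C15=C17.

28 ⇒ 25 (key disconnection). The bonds C6–C13 and C9–C10 are cut. This removes both quaternary centres, rings B and D and three stereocentres at once, and it follows the natural polarity: C13 as a tertiary benzylic oxyallyl cation, C6 and C9 as termini of a cyclic s-cis diene. What remains is a benzocycloheptene with one stereocentre (C18) and a monocyclic diene. The forward step demands cation capture faster than loss of a C14 proton, a diene that stays monomeric and cannot shift hydrogen (the C7 ketal blocks this and becomes the ketone), and C7 ending over the arene. In 25 the leaving group on C13 is a hydroxyl group and the C11 enol ether an ethyl ether. A chloride and a silyl enol ether would have to be made by chlorination and enolisation beside the second methyl ketone and the diene, which cannot be done selectively.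

25 ⇒ 24 ⇒ 22. The C4–C2 bond is cut to a C4–O bond (dienyl sulfonate, then C4 ketone). Bringing in the acetyl group last, under neutral palladium catalysis, means the two methyl ketone units never have to be distinguished and the sensitive diene exists for one step only. The demand is regioselective enolisation of 22 at C9.

22 ⇒ 21 ⇒ 20. With C4 returned to the alcohol level, the C13–C11 bond is cut and C13 becomes a ketone. One addition of a two-carbon acyl-anion equivalent creates the quaternary carbinol, C11, C10 and the enol ether together. It requires a hindered, enolisable ketone to accept a carbon nucleophile while C4 is shielded as its alkoxide.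

20 ⇒ 19. The C15=C17 double bond is cut (ring-closing metathesis), opening the seven-membered ring to two terminal alkenes. The forward step must form a trisubstituted cycloalkene and leave the ring A alkene alone.

19 ⇒ 13 + 16; 16 ⇒ 14. The C26–C13 bond is cut to an aryl bromide and an acyl donor carrying C13–C16. Bromine is the smallest ortho substituent that can pass through the earlier steps. The demand is an aryl-metal species that acylates without removing the C18 proton.

13 ⇒ 11 ⇒ 9. The oxygen pattern of ring A is traced back: C7 ketal and C5–H to a C5 carbonyl and a C7 enol ether (reduction, allylic transposition), and the C4 hydroxyl to a C–H bond (enolate oxidation). This converts the symmetric dione unit into the C7/C4 oxygenation that the diene needs. The forward steps need kinetic enolisation at C4 and capture of an allyl cation at C7.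

9 ⇒ 8 ⇒ 6 + 7. After removal of the enol ether methyl group, the C18–C6 bond is cut at the allylic position, with the acidic carbon of 7 as nucleophile. This is the only step that creates absolute configuration, and it does so by catalysis. The demand is branched, enantioselective attack at a terminus flanked by two ortho substituents.

6 ⇒ 5 ⇒ 4 ⇒ 3 ⇒ 1. The allylic carbonate is traced through the alcohol and the unsaturated ester to the aldehyde (cut at C18=C17), and the formyl group is removed from the arene (C19–C18). The formylation must occur between bromine and a methoxy group.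

## Other disconnections considered

Alternative 1: The cut goes through the benzene ring (C19–C26, C20–C22, C23–C24). Ring D and the arene would be formed last from the 1,6-diyne A1, in which C13 and C18 of the finished bicyclic dione each carry an ethynyl pinacol boronate, and from ethyne A2. The forward key step would be a crossed [2+2+2] cyclotrimerisation on a rhodium or cobalt catalyst to the aryl bis(boronate) A3, followed by oxidation of both C–B bonds to 34.
- In its favour: a three-atom tether between the alkynes is the best case for such a cyclotrimerisation, the arene never needs protecting groups, and the boronates mark the two oxygen positions without any regiochemical question.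
- Against it here: the step makes no stereocentre and does not touch the C6–C13 problem. A1 must already hold rings A, B and C, both quaternary carbons and all five stereocentres, and its quaternary propargylic C13 next to the C11 ketone is harder to build than an aryl-bearing one. The C15=C17 alkene lies between the two alkynes and may enter the metallacycle, A2 trimerises on its own, and alkynyl boronates are prone to protodeborylation.
- Comparison: Alternative 1 is the better plan at the end (mild C–B oxidation instead of oxidative demethylation) and at least the equal in the reliability of the key bond formation as such. It is weaker on structure, because its key step simplifies only the flat part of the molecule, and on overall step economy, because the route to A1 would still need a disconnection of the kind chosen here.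

Alternative 2: The cut is at C13–C14 and C17–C18, so ring C would come from a (4+3) cycloaddition in which the diene is a 2H-indene. Zinc–copper couple would reduce the 1,3-dibromoindane A4 (C6 carrying ring B and a silyloxyethyl chain) to the 2H-indene A6 and 1,1,3,3-tetrabromoacetone A5 to the zinc-bound dibromo-oxyallyl cation A7. These would combine across C13 and C18, and debromination in the same flask would give the tetracyclic ketone A8 with the arene restored.
- In its favour: two benzylic stereocentres and ring C come from simple partners in one intermolecular step, and rearomatisation drives it. The geminal substitution at C6 blocks the hydrogen shift that usually destroys such dienes. A7 should approach anti to the bulky ketal carbon C7, which is the required sense. No hindered aryl organometallic is needed.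
- Against it here: the C13 bromide of A4 is an α-bromo ketone, which zinc should reduce to an enolate more readily than it builds A6. The diene terminus C13 is fully substituted and conjugated to the C11 carbonyl, a poor partner for a bulky electrophile that must make a quaternary centre intermolecularly. Quaternary C6 of A4 has to be made enantiopure beforehand. A8 still lacks C1–C3 and C16, so the C15 ketone must later become the C15 methyl alkene regioselectively (C14 and C17 compete) and ring A must be closed with control at C4.
- Comparison: Alternative 2 is the equal or better in convergence and in the intrinsic facial bias of its key step. It is weaker mechanistically (three reducible C–Br sites of different kinds in one pot) and in step economy after the key step, where 28 already holds every carbon but C1.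

Alternative 3: The cut is at C13–C26 and C18–C19, so the arene would be delivered as an aryne onto a bicyclic enolate–enone. A fluoride source would unmask nucleophilic C13 of the trimethylsilyl enol ether A9 (rings B and C with the prenyl group on C6) and release 3,6-dimethoxybenzyne A11 from the silyl triflate A10. C13 would add to A11, and the carbanion left at C19 would add 1,4 to the ring C enone at C18, closing ring D and giving the triketone A12.
- In its favour: A11 is symmetric, so no regiochemistry arises. A9 is a decalin-type dione of the kind that amine-catalysed annulations deliver enantioenriched, which sets quaternary C6 by established chemistry. The aryne should add anti to the prenyl group, the required face. Ring A could then be closed by oxidative radical cyclisation of C9 onto the prenyl alkene, which gives the isopropenyl group directly.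
- Against it here: C13 is a fully substituted enolate carbon next to quaternary C6, and arynes offered such enolates can instead undergo O-arylation, [2+2] addition with ring cleavage, or an ene reaction with the prenyl group. The C19 carbanion has the C11 carbonyl two atoms away, so four-ring closure there competes with the wanted conjugate addition. As in Alternative 2, A12 lacks the C15 methyl alkene, whose regioselective introduction between C14 and C17 is unsolved.
- Comparison: Alternative 3 is the better in convergence, in avoiding any hindered aryl-metal species or allylic substitution at a doubly ortho-substituted arene, and in how early absolute configuration is set. It is the equal in the number of bonds and rings its key step makes. It is weaker in the predictability of the key step, which must beat several aryne pathways at the most hindered carbon of the molecule, and in the late adjustment at C15.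

Key step: step 16

Assumption: the leaving group on C13 and the O-alkyl or O-silyl group on C11 are spectator groups of the cation precursor and may be exchanged; the configurations written for 25 and 28 were checked atom by atom against 34 and are consistent with it.

## Route

Step 1
Reactants: 1 2-bromo-1,4-dimethoxybenzene
Product: 3 2-bromo-3,6-dimethoxybenzaldehyde, via 2-bromo-3,6-dimethoxyphenyllithium 2 (not isolated)
Conditions: LiN(i-Pr)2, THF, −78 °C; DMF, −78 → 0 °C; aq. NH4Cl
Reagents that add atoms: N,N-dimethylformamide, CN(C)C=O
Why: Directed ortho-lithiation and formylation; the proton between bromine and methoxy is the most acidic, and at −78 °C the aryllithium is trapped before it can lose LiBr.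

Step 2
Reactants: 3 2-bromo-3,6-dimethoxybenzaldehyde
Product: 4 ethyl (2E)-3-(2-bromo-3,6-dimethoxyphenyl)prop-2-enoate
Conditions: (EtO)2P(O)CH2CO2Et, NaH, THF, 0 °C → rt
Reagents that add atoms: triethyl phosphonoacetate, CCOC(=O)CP(=O)(OCC)OCC
Why: Horner–Wadsworth–Emmons olefination; the stabilised phosphonate anion should give the E-alkene also with the doubly ortho-substituted aldehyde.

Step 3
Reactants: 4 ethyl (2E)-3-(2-bromo-3,6-dimethoxyphenyl)prop-2-enoate
Product: 5 (2E)-3-(2-bromo-3,6-dimethoxyphenyl)prop-2-en-1-ol
Conditions: i-Bu2AlH (2.2 equiv), CH2Cl2, −78 °C; aq. potassium sodium tartrate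
Reagents that add atoms: none
Why: 1,2-reduction of the unsaturated ester by the aluminium hydride at low temperature; aryl bromide and alkene geometry are not affected.

Step 4
Reactants: 5 (2E)-3-(2-bromo-3,6-dimethoxyphenyl)prop-2-en-1-ol
Product: 6 (2E)-3-(2-bromo-3,6-dimethoxyphenyl)prop-2-en-1-yl methyl carbonate
Conditions: ClCO2Me, pyridine, CH2Cl2, 0 °C
Reagents that add atoms: methyl chloroformate, COC(=O)Cl
Why: O-acylation of the primary allylic alcohol; the methyl carbonate is the leaving group that also releases methoxide as the internal base of step 5.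

Step 5
Reactants: 6 (2E)-3-(2-bromo-3,6-dimethoxyphenyl)prop-2-en-1-yl methyl carbonate; 7 cyclopentane-1,3-dione
Product: 8 2-[(1S)-1-(2-bromo-3,6-dimethoxyphenyl)prop-2-en-1-yl]cyclopentane-1,3-dione
Conditions: [Ir(cod)Cl]2 (2 mol %), (Ra,R,R)-1,1′-binaphthyl-2,2′-diyl N,N-bis[1-(2-methoxyphenyl)ethyl]phosphoramidite (4 mol %), n-PrNH2 pre-activation, 7 (2 equiv), THF, 35 °C
Reagents that add atoms: none
Why: Iridium-catalysed asymmetric allylic alkylation: the cyclometalated iridium phosphoramidite ionises the carbonate, and the dione enolate attacks the aryl-bearing allyl terminus to give the branched product; any O-allylated dione can re-ionise and funnel to the C-allyl product. C18 is set here as S, the ligand enantiomer being chosen from the facial preference known for stabilised carbon nucleophiles on aryl allyl carbonates.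

Step 6
Reactants: 8 2-[(1S)-1-(2-bromo-3,6-dimethoxyphenyl)prop-2-en-1-yl]cyclopentane-1,3-dione
Product: 9 2-[(1S)-1-(2-bromo-3,6-dimethoxyphenyl)prop-2-en-1-yl]-3-methoxycyclopent-2-en-1-one
Conditions: MeOH, TsOH·H2O (5 mol %), 3 Å molecular sieves, 50 °C
Reagents that add atoms: methanol, CO
Why: Acid-catalysed enol etherification of the 2-substituted 1,3-dione; the dione is symmetric, so a single vinylogous ester should form, with C5 as carbonyl and C7 as enol ether carbon.

Step 7
Reactants: 9 2-[(1S)-1-(2-bromo-3,6-dimethoxyphenyl)prop-2-en-1-yl]-3-methoxycyclopent-2-en-1-one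
Product: 11 5-hydroxy-3-methoxy-2-[(1S)-1-(2-bromo-3,6-dimethoxyphenyl)prop-2-en-1-yl]cyclopent-2-en-1-one (both epimers at the carbinol carbon), via potassium dienolate 10 (not isolated)
Conditions: KN(SiMe3)2, THF, −78 °C; 2-(phenylsulfonyl)-3-phenyloxaziridine, −78 °C; aq. NH4Cl
Reagents that add atoms: 2-(phenylsulfonyl)-3-phenyloxaziridine, O=S(=O)(c1ccccc1)N1OC1c1ccccc1
Why: Kinetic α′-deprotonation of the vinylogous ester at C4 and electrophilic hydroxylation of the enolate by the N-sulfonyloxaziridine; the new carbinol centre is oxidised in step 13, so its configuration does not matter.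

Step 8
Reactants: 11 5-hydroxy-3-methoxy-2-[(1S)-1-(2-bromo-3,6-dimethoxyphenyl)prop-2-en-1-yl]cyclopent-2-en-1-one
Product: 13 4,4-dimethoxy-3-[(1S)-1-(2-bromo-3,6-dimethoxyphenyl)prop-2-en-1-yl]cyclopent-2-en-1-ol (both carbinol epimers), via diol 12 (not isolated)
Conditions: i-Bu2AlH (3 equiv), CH2Cl2, −78 °C; aq. potassium sodium tartrate; crude 12, MeOH, PPTS (10 mol %), 3 Å molecular sieves, 0 °C; Et3N
Reagents that add atoms: methanol, CO
Why: 1,2-reduction of the vinylogous ester carbonyl, then acid-catalysed allylic transposition: the C5 hydroxyl ionises to a methoxy-stabilised allyl cation that methanol captures at C7. This is the carbonyl transposition of 3-alkoxyenones stopped at the dimethyl ketal, and it places the ketal on C7, a hydrogen on C5 and the first diene double bond at C6=C5.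

Step 9
Reactants: 14 methallyl chloride (3-chloro-2-methylprop-1-ene)
Product: 16 N-methoxy-N,3-dimethylbut-3-enamide, via methallylmagnesium chloride 15 (not isolated)
Conditions: Mg, THF, 0 °C; added to ClC(O)N(OMe)Me, THF, −78 °C
Reagents that add atoms: N-methoxy-N-methylcarbamoyl chloride, CON(C)C(Cl)=O
Why: Grignard formation and acylation by the carbamoyl chloride; inverse addition at −78 °C keeps the far more electrophilic acid chloride in excess, so the reaction should stop at the amide.

Step 10
Reactants: 13 4,4-dimethoxy-3-[(1S)-1-(2-bromo-3,6-dimethoxyphenyl)prop-2-en-1-yl]cyclopent-2-en-1-ol; 16 N-methoxy-N,3-dimethylbut-3-enamide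
Product: 19 1-{2-[(1R)-1-(3-hydroxy-5,5-dimethoxycyclopent-1-en-1-yl)prop-2-en-1-yl]-3,6-dimethoxyphenyl}-3-methylbut-3-en-1-one, via aryllithium lithium alkoxide 17 (not isolated), via arylmagnesium bromide 18 (not isolated)
Conditions: t-BuLi (3.1 equiv), THF, −78 °C; MgBr2·OEt2; 16, −78 → 0 °C; pH 7 buffer
Reagents that add atoms: none
Why: Bromine–lithium exchange (the first equivalent removes the hydroxyl proton), transmetalation to the less basic aryl Grignard reagent, and acylation by the N-methoxy-N-methylamide, whose chelated adduct releases the β,γ-unsaturated ketone only on work-up. C18 is not touched; its descriptor becomes R by priority change only.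

Step 11
Reactants: 19 1-{2-[(1R)-1-(3-hydroxy-5,5-dimethoxycyclopent-1-en-1-yl)prop-2-en-1-yl]-3,6-dimethoxyphenyl}-3-methylbut-3-en-1-one
Product: 20 (9R)-9-(3-hydroxy-5,5-dimethoxycyclopent-1-en-1-yl)-1,4-dimethoxy-7-methyl-6,9-dihydro-5H-benzo[7]annulen-5-one
Conditions: second-generation Grubbs catalyst RuCl2(=CHPh)(PCy3)(H2IMes) (5 mol %), 1,4-benzoquinone (10 mol %), CH2Cl2 (0.005 M), 40 °C
Reagents that add atoms: none
Why: Ring-closing metathesis of the vinyl group with the 1,1-disubstituted methallyl alkene closes the seven-membered ring and forms the C15=C17 trisubstituted alkene; the trisubstituted ring A alkene is a spectator, and benzoquinone suppresses isomerisation of the β,γ-unsaturated ketone.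

Step 12
Reactants: 20 (9R)-9-(3-hydroxy-5,5-dimethoxycyclopent-1-en-1-yl)-1,4-dimethoxy-7-methyl-6,9-dihydro-5H-benzo[7]annulen-5-one
Product: 21 (9R)-5-(1-ethoxyethenyl)-9-(3-hydroxy-5,5-dimethoxycyclopent-1-en-1-yl)-1,4-dimethoxy-7-methyl-6,9-dihydro-5H-benzo[7]annulen-5-ol (both epimers at the new carbinol C13)
Conditions: ethyl vinyl ether, t-BuLi, THF, −78 → 0 °C; CeCl3, −78 °C; then 20; aq. NaHCO3
Reagents that add atoms: ethyl vinyl ether, C=COCC
Why: 1,2-addition of the (1-ethoxyvinyl)cerium reagent, an acetyl-anion equivalent, to the hindered C13 ketone, with cerium suppressing enolisation toward C14. One step installs C11, C10, the enol ether and the tertiary hydroxyl leaving group, and both C13 epimers give the same cation later.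

Step 13
Reactants: 21 (9R)-5-(1-ethoxyethenyl)-9-(3-hydroxy-5,5-dimethoxycyclopent-1-en-1-yl)-1,4-dimethoxy-7-methyl-6,9-dihydro-5H-benzo[7]annulen-5-ol
Product: 22 4,4-dimethoxy-3-[(9R)-5-(1-ethoxyethenyl)-5-hydroxy-1,4-dimethoxy-7-methyl-6,9-dihydro-5H-benzo[7]annulen-9-yl]cyclopent-2-en-1-one
Conditions: MnO2 (activated, 20 equiv), CH2Cl2, rt
Reagents that add atoms: none
Why: Selective oxidation of the secondary allylic alcohol on manganese dioxide; the tertiary carbinol cannot be oxidised, and the neutral conditions spare the enol ether and the ketal.

Step 14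
Reactants: 22 4,4-dimethoxy-3-[(9R)-5-(1-ethoxyethenyl)-5-hydroxy-1,4-dimethoxy-7-methyl-6,9-dihydro-5H-benzo[7]annulen-9-yl]cyclopent-2-en-1-one
Product: 24 5,5-dimethoxy-4-[(9R)-5-(1-ethoxyethenyl)-5-hydroxy-1,4-dimethoxy-7-methyl-6,9-dihydro-5H-benzo[7]annulen-9-yl]cyclopenta-1,3-dien-2-yl trifluoromethanesulfonate, via dilithium alkoxide dienolate 23 (not isolated)
Conditions: LiN(i-Pr)2 (2.2 equiv), THF, −78 °C; N-(5-chloropyridin-2-yl)bis(trifluoromethanesulfonyl)imide, −78 °C; aq. NaHCO3
Reagents that add atoms: N-(5-chloropyridin-2-yl)bis(trifluoromethanesulfonyl)imide, O=S(=O)(N(c1ccc(Cl)cn1)S(=O)(=O)C(F)(F)F)C(F)(F)F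
Why: Kinetic enolisation at C9, the only α-methylene (the γ-proton on C18 is hindered and lies near the alkene plane), and O-sulfonylation of the enolate to the dienyl triflate. Loss of methoxide from C7 would give a cyclopentadienone and should not compete, and the hindered tertiary alkoxide should stay unsulfonylated at −78 °C.

Step 15
Reactants: 24 5,5-dimethoxy-4-[(9R)-5-(1-ethoxyethenyl)-5-hydroxy-1,4-dimethoxy-7-methyl-6,9-dihydro-5H-benzo[7]annulen-9-yl]cyclopenta-1,3-dien-2-yl trifluoromethanesulfonate
Product: 25 1-{5,5-dimethoxy-4-[(9R)-5-(1-ethoxyethenyl)-5-hydroxy-1,4-dimethoxy-7-methyl-6,9-dihydro-5H-benzo[7]annulen-9-yl]cyclopenta-1,3-dien-2-yl}ethan-1-one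
Conditions: Pd(PPh3)4 (5 mol %), LiCl, Me4Sn, CO (3 atm), THF, 50 °C; used at once
Reagents that add atoms: carbon monoxide, [C-]#[O+]; tetramethylstannane, C[Sn](C)(C)C
Why: Carbonylative Stille coupling: oxidative addition of the dienyl triflate to zerovalent palladium, CO insertion and methyl transfer from tin give the methyl ketone under neutral conditions. The acetyl group therefore arrives after every enolisation and organometallic step, and the acid-labile carbinol and enol ether meet neither acid nor base.

Step 16
Reactants: 25 1-{5,5-dimethoxy-4-[(9R)-5-(1-ethoxyethenyl)-5-hydroxy-1,4-dimethoxy-7-methyl-6,9-dihydro-5H-benzo[7]annulen-9-yl]cyclopenta-1,3-dien-2-yl}ethan-1-one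
Product: 28 pentacyclic C4-acetyl enone with C7 dimethyl ketal (C6/C9/C13/C18 as in 34), via 2-ethoxyallyl cation triflate 26 (not isolated), via pentacyclic ethyl enol ether 27 (not isolated)
Conditions: Tf2O (1.1 equiv), 2,6-lutidine (3 equiv), CH2Cl2 (0.01 M), −78 → −40 °C; then aq. NaH2PO4 (pH 4)/THF, 0 °C
Reagents that add atoms: water, O
Why: Triflic anhydride sulfonylates the tertiary hydroxyl group and the triflate ionises at once to the tertiary, benzylic 2-ethoxyallyl cation 26 (C13–C11–C10) while 2,6-lutidine keeps the medium non-acidic; the C7 ketal survives because its ionisation would create a cyclopentadienyl cation. The closest known reaction type is the intramolecular (4+3) cycloaddition of alkoxyallyl cations generated from 2-alkoxyallylic alcohols with triflic anhydride and a hindered pyridine, and of siloxyallyl cations with tethered cyclopentadienes. Ring D closes first: diene terminus C6, held over the seven-membered ring by C18, attacks C13 in a five-membered closure exo to the C6=C5 bond, which bridges the benzocycloheptene into rings C and D. Ring B closes second: the allyl cation C5–C4–C9 left on the diene, with the acetyl group on its nodal carbon C4, is captured at C9 by enol ether carbon C10 in a six-membered closure endo to the enol ether double bond, completing the seven-membered ring C6–C5–C4–C9–C10–C11–C13; the resulting O-ethyl oxocarbenium ion loses a proton to 27, which the buffered work-up hydrolyses to the C11 ketone. C13 is set by the tether, since C6 can reach only the cation face on the side of the C18–C6 bond, and C9 is set by the ring, since both new bonds must lie on one face of the planar cyclopentadiene. C6 is set by which flank of the diene lies over the arene: closure at C9 needs C10 and C7 on the same side, and the cation should turn its ethoxy oxygen toward C14H2 and its methylene C10 toward the aryl group, away from the C24 methoxy oxygen, so C7 should end over the arene as in 34. The step needs capture of the cation to outrun loss of a C14 proton, and closure at C9 to beat closure at C5; the five-membered reach of C6, the low temperature and the locked s-cis diene, whose termini match the span of the allyl unit, are what should secure this.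

Step 17
Reactants: 28 pentacyclic C4-acetyl enone with C7 dimethyl ketal
Product: 29 pentacyclic C4-acetyl enone with C7 and C11 ketones (stereocentres unchanged)
Conditions: 1 M aq. HCl, THF, rt → 40 °C
Reagents that add atoms: water, O
Why: Acid hydrolysis of the bridging dimethyl ketal, which after the cycloaddition is an ordinary ketal; only the enone, the aryl ethers and the trisubstituted ring alkene are present, and these should tolerate dilute acid. Removing the ketal first frees the exo face of ring A for step 18.

Step 18
Reactants: 29 pentacyclic C4-acetyl enone with C7 and C11 ketones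
Product: 31 C4,C5-dihydro triketone with exo acetyl group (C4 as in 34), via endo-acetyl epimer 30 (not isolated)
Conditions: [(Ph3P)CuH]6 (0.5 equiv), THF, H2O (5 equiv), rt; then DBU (0.5 equiv), rt
Reagents that add atoms: none
Why: Conjugate reduction of the enone by the copper hydride, which leaves isolated ketones and the unactivated C15=C17 alkene alone. Protonation of the enolate on the open exo face should give mainly the endo acetyl epimer, and base equilibration through the C4 enolate then moves the acetyl group exo, away from C10, C11 and C14 beneath the two-carbon bridge; this sets C4.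

Step 19
Reactants: 31 C4,C5-dihydro triketone with exo acetyl group
Product: 32 hydroquinone dimethyl ether of 34 (isopropenyl on C4; C7 and C11 ketones)
Conditions: Ph3PCH3Br, KOt-Bu, THF, 0 °C; then 31 (1.2 equiv of ylide), 0 °C → rt
Reagents that add atoms: methyltriphenylphosphonium bromide, C[P+](c1ccccc1)(c1ccccc1)c1ccccc1.[Br-]
Why: Wittig methylenation adds C1. The methyl ketone is the least hindered carbonyl (C11 is flanked by quaternary C13 and the arene, C7 by quaternary C6 and by the exo substituent itself), and any epimerisation at C4 by the basic ylide returns the exo isomer.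

Step 20
Reactants: 32 hydroquinone dimethyl ether of 34
Product: 34 CNP0287617.1, via p-quinone 33 (not isolated)
Conditions: (NH4)2Ce(NO3)6 (2.5 equiv), MeCN/H2O, 0 °C; then aq. Na2S2O4, EtOAc, rt, under argon
Reagents that add atoms: water, O
Why: Oxidative demethylation of the 1,4-dimethoxyarene by tetravalent cerium to the p-quinone, which should not touch alkenes or ketones at 0 °C, then dithionite reduction to the hydroquinone; no stereocentre is involved.

## Compound list

1 | 2-bromo-1,4-dimethoxybenzene | COc1ccc(OC)c(Br)c1 | starting material
2 | 2-bromo-3,6-dimethoxyphenyllithium | [Li]c1c(Br)c(OC)ccc1OC | intermediate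
3 | 2-bromo-3,6-dimethoxybenzaldehyde | O=Cc1c(Br)c(OC)ccc1OC | intermediate
4 | ethyl (2E)-3-(2-bromo-3,6-dimethoxyphenyl)prop-2-enoate | CCOC(=O)/C=C/c1c(Br)c(OC)ccc1OC | intermediate
5 | (2E)-3-(2-bromo-3,6-dimethoxyphenyl)prop-2-en-1-ol | OC/C=C/c1c(Br)c(OC)ccc1OC | intermediate
6 | (2E)-3-(2-bromo-3,6-dimethoxyphenyl)prop-2-en-1-yl methyl carbonate | COC(=O)OC/C=C/c1c(Br)c(OC)ccc1OC | intermediate
7 | cyclopentane-1,3-dione | O=C1CCC(=O)C1 | starting material
8 | 2-[(1S)-1-(2-bromo-3,6-dimethoxyphenyl)prop-2-en-1-yl]cyclopentane-1,3-dione (largely enolised) | C=C[C@@H](C1C(=O)CCC1=O)c1c(OC)ccc(OC)c1Br | intermediate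
9 | 2-[(1S)-1-(2-bromo-3,6-dimethoxyphenyl)prop-2-en-1-yl]-3-methoxycyclopent-2-en-1-one | C=C[C@@H](C1=C(OC)CCC1=O)c1c(OC)ccc(OC)c1Br | intermediate
10 | potassium dienolate of 9 (deprotonated at C4, C18 unchanged) | C=C[C@@H](C1=C(OC)CC=C1O[K])c1c(OC)ccc(OC)c1Br | intermediate
11 | 5-hydroxy-3-methoxy-2-[(1S)-1-(2-bromo-3,6-dimethoxyphenyl)prop-2-en-1-yl]cyclopent-2-en-1-one, both carbinol epimers | C=C[C@@H](C1=C(OC)CC(O)C1=O)c1c(OC)ccc(OC)c1Br | intermediate
12 | 4-methoxy-3-[(1S)-1-(2-bromo-3,6-dimethoxyphenyl)prop-2-en-1-yl]cyclopent-3-ene-1,2-diol, diastereomer mixture | C=C[C@@H](C1=C(OC)CC(O)C1O)c1c(OC)ccc(OC)c1Br | intermediate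
13 | 4,4-dimethoxy-3-[(1S)-1-(2-bromo-3,6-dimethoxyphenyl)prop-2-en-1-yl]cyclopent-2-en-1-ol, both carbinol epimers | C=C[C@@H](C1=CC(O)CC1(OC)OC)c1c(OC)ccc(OC)c1Br | intermediate
14 | methallyl chloride (3-chloro-2-methylprop-1-ene) | C=C(C)CCl | starting material
15 | methallylmagnesium chloride | C=C(C)C[Mg]Cl | intermediate
16 | N-methoxy-N,3-dimethylbut-3-enamide | C=C(C)CC(=O)N(C)OC | intermediate
17 | aryllithium lithium alkoxide from 13 (Li in place of Br and of the hydroxyl H, C18 unchanged) | C=C[C@@H](C1=CC(O[Li])CC1(OC)OC)c1c(OC)ccc(OC)c1[Li] | intermediate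
18 | arylmagnesium bromide from 17 (MgBr on C26 and on the alkoxide O, C18 unchanged) | C=C[C@@H](C1=CC(O[Mg]Br)CC1(OC)OC)c1c(OC)ccc(OC)c1[Mg]Br | intermediate
19 | 1-{2-[(1R)-1-(3-hydroxy-5,5-dimethoxycyclopent-1-en-1-yl)prop-2-en-1-yl]-3,6-dimethoxyphenyl}-3-methylbut-3-en-1-one | C=C[C@@H](C1=CC(O)CC1(OC)OC)c1c(OC)ccc(OC)c1C(=O)CC(C)=C | intermediate
20 | (9R)-9-(3-hydroxy-5,5-dimethoxycyclopent-1-en-1-yl)-1,4-dimethoxy-7-methyl-6,9-dihydro-5H-benzo[7]annulen-5-one | OC1C=C(C(OC)(OC)C1)[C@@H]1C=C(C)CC(=O)c2c(OC)ccc(OC)c21 | intermediate
21 | (9R)-5-(1-ethoxyethenyl)-9-(3-hydroxy-5,5-dimethoxycyclopent-1-en-1-yl)-1,4-dimethoxy-7-methyl-6,9-dihydro-5H-benzo[7]annulen-5-ol, both C5 (= C13) epimers | OC1C=C(C(OC)(OC)C1)[C@@H]1C=C(C)CC(O)(C(=C)OCC)c2c(OC)ccc(OC)c21 | intermediate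
22 | 4,4-dimethoxy-3-[(9R)-5-(1-ethoxyethenyl)-5-hydroxy-1,4-dimethoxy-7-methyl-6,9-dihydro-5H-benzo[7]annulen-9-yl]cyclopent-2-en-1-one | O=C1C=C(C(OC)(OC)C1)[C@@H]1C=C(C)CC(O)(C(=C)OCC)c2c(OC)ccc(OC)c21 | intermediate
23 | dilithium alkoxide dienolate of 22 (enolate O on C4, double bonds C4=C9 and C5=C6) | [Li]OC1=CC(OC)(OC)C(=C1)[C@@H]1C=C(C)CC(O[Li])(C(=C)OCC)c2c(OC)ccc(OC)c21 | intermediate
24 | 5,5-dimethoxy-4-[(9R)-5-(1-ethoxyethenyl)-5-hydroxy-1,4-dimethoxy-7-methyl-6,9-dihydro-5H-benzo[7]annulen-9-yl]cyclopenta-1,3-dien-2-yl trifluoromethanesulfonate | O=S(=O)(OC1=CC(OC)(OC)C(=C1)[C@@H]1C=C(C)CC(O)(C(=C)OCC)c2c(OC)ccc(OC)c21)C(F)(F)F | intermediate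
25 | 1-{5,5-dimethoxy-4-[(9R)-5-(1-ethoxyethenyl)-5-hydroxy-1,4-dimethoxy-7-methyl-6,9-dihydro-5H-benzo[7]annulen-9-yl]cyclopenta-1,3-dien-2-yl}ethan-1-one (key-step precursor) | CC(=O)C1=CC(OC)(OC)C(=C1)[C@@H]1C=C(C)CC(O)(C(=C)OCC)c2c(OC)ccc(OC)c21 | intermediate
26 | 2-ethoxyallyl cation (C13–C11–C10) of 25 as its triflate | CC(=O)C1=CC(OC)(OC)C(=C1)[C@@H]1C=C(C)C[C+](C(=C)OCC)c2c(OC)ccc(OC)c21.[O-]S(=O)(=O)C(F)(F)F | intermediate
27 | pentacyclic cycloadduct as C10=C11 ethyl enol ether (C4-acetyl enone, C7 dimethyl ketal; C6, C9, C13, C18 as in 34) | CC(=O)C1=C[C@@]23C(OC)(OC)[C@@H]1C=C(OCC)[C@@]21CC(C)=C[C@@H]3c2c(OC)ccc(OC)c21 | intermediate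
28 | pentacyclic (4+3) adduct: C4-acetyl C4=C5 enone, C7 dimethyl ketal, C11 ketone, arene dimethyl ether; C6, C9, C13, C18 as in 34, C7 over the arene | CC(=O)C1=C[C@@]23C(OC)(OC)[C@@H]1CC(=O)[C@@]21CC(C)=C[C@@H]3c2c(OC)ccc(OC)c21 | intermediate
29 | as 28 with C7 ketone (C4-acetyl enone, C7 and C11 ketones) | CC(=O)C1=C[C@@]23C(=O)[C@@H]1CC(=O)[C@@]21CC(C)=C[C@@H]3c2c(OC)ccc(OC)c21 | intermediate
30 | C4,C5-dihydro triketone, acetyl endo (toward C10–C11), C4 epimer of 31 | CC(=O)[C@@H]1C[C@@]23C(=O)[C@@H]1CC(=O)[C@@]21CC(C)=C[C@@H]3c2c(OC)ccc(OC)c21 | intermediate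
31 | C4,C5-dihydro triketone, acetyl exo (toward C7), C4 as in 34 | CC(=O)[C@H]1C[C@@]23C(=O)[C@@H]1CC(=O)[C@@]21CC(C)=C[C@@H]3c2c(OC)ccc(OC)c21 | intermediate
32 | hydroquinone dimethyl ether of 34 (exo isopropenyl on C4, C7 and C11 ketones) | C=C(C)[C@H]1C[C@@]23C(=O)[C@@H]1CC(=O)[C@@]21CC(C)=C[C@@H]3c2c(OC)ccc(OC)c21 | intermediate
33 | p-quinone corresponding to 34 | C=C(C)[C@H]1C[C@@]23C(=O)[C@@H]1CC(=O)[C@@]21CC(C)=C[C@@H]3C2=C1C(=O)C=CC2=O | intermediate
34 | CNP0287617.1 (C18 as set in step 5; C7 bridge over the hydroquinone; isopropenyl exo on C4) | C=C(C)[C@H]1C[C@@]23C(=O)[C@@H]1CC(=O)[C@@]21CC(C)=C[C@@H]3c2c(O)ccc(O)c21 | target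

## Step count and least certain steps

Total: 20 steps. Longest linear sequence: 19 steps (1 → 34 through steps 1–8 and 10–20); step 9 is a one-step branch.

Step 5 (allylic alkylation). Most likely failure: slow ionisation and poor branched selectivity because the allyl terminus carries an aryl group with two ortho substituents, together with O-allylation or double allylation of the acidic dione. Fallback, from 5 and 7 back to 8: Mitsunobu O-alkylation of 7 with 5 (PPh3, diisopropyl azodicarboxylate, THF) would give 3-{[(2E)-3-(2-bromo-3,6-dimethoxyphenyl)prop-2-en-1-yl]oxy}cyclopent-2-en-1-one F1. Thermal Claisen rearrangement (xylene, 160 °C) would carry the aryl-bearing allyl carbon onto C6 and give racemic 2-[1-(2-bromo-3,6-dimethoxyphenyl)prop-2-en-1-yl]cyclopentane-1,3-dione F2. Preparative chromatography on a chiral stationary phase would then deliver 8. This turns O-allylation into the productive path and makes the branched connectivity intramolecularly, at the price of a resolution.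

Step 10 (aryl-metal acylation). Most likely failure: protonation of the hindered aryl-metal species by the acidic α-methylene of 16, or by the C18–H of a second molecule, which would also erode the configuration, instead of addition to the amide. Fallback, from 13 back to 19: the aryllithium 17 is quenched at −78 °C with N-methoxy-N-methylcarbamoyl chloride, which has no acidic proton, to give 2-[(1R)-1-(3-hydroxy-5,5-dimethoxycyclopent-1-en-1-yl)prop-2-en-1-yl]-N,3,6-trimethoxy-N-methylbenzamide F3. Methallylmagnesium chloride 15 (excess, THF, −78 → 0 °C) is then added to F3 to give 19. The polarity of the C13–C14 bond construction is reversed.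

Step 15 (carbonylative coupling). Most likely failure: methyl transfer without CO insertion, and at 50 °C [4+2] dimerisation of the dienes or intramolecular cycloaddition of the acyl diene with the enol ether. Fallback, from 24 back to 25: Nozaki–Hiyama–Kishi coupling of 24 with acetaldehyde (CrCl2, NiCl2 cat., DMF, rt) would give 1-{5,5-dimethoxy-4-[(9R)-5-(1-ethoxyethenyl)-5-hydroxy-1,4-dimethoxy-7-methyl-6,9-dihydro-5H-benzo[7]annulen-9-yl]cyclopenta-1,3-dien-2-yl}ethan-1-ol F4, and MnO2 (CH2Cl2, rt) would oxidise the dienylic alcohol to 25. Both operations run at room temperature and without CO.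

Step 16 (key step). Most likely failure: loss of a C14 proton from the cation, outrunning capture by a diene that the acyl group and the ketal oxygens make a weak nucleophile. The second concern is bonding on the other diene flank, which would place C7 over the C14–C15=C17 bridge. Fallback, from 25 back to 28: the acetyl group is taken to the alcohol level for the cycloaddition, so the diene is no longer cross-conjugated with a carbonyl group.
- i-Bu2AlH (CH2Cl2, −78 °C) reduces 25 to the dienyl carbinol F4.
- TBSCl and imidazole silylate only the secondary hydroxyl, giving the tert-butyldimethylsilyl ether F5.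
- The same Tf2O/2,6-lutidine ionisation and buffered work-up give the pentacyclic adduct with a 1-(silyloxy)ethyl group on C4, F6.
- Bu4NF gives the pentacyclic allylic alcohol F7, and MnO2 returns 28.

Step 19 (methylenation). Most likely failure: olefination at the strained C7 ketone in competition with the methyl ketone, or aldol chemistry between the carbonyl groups under the basic ylide. Fallback, from 28 back to 32: the C7 ketal is kept as a protecting group through the olefination.
- Conjugate reduction and equilibration of 28 ([(Ph3P)CuH]6; DBU) would give the ketal-protected exo methyl ketone F8.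
- Wittig methylenation, where only the heavily hindered C11 ketone competes, would give the isopropenyl ketal F9.
- Hydrolysis (1 M aq. HCl, THF) would give 32.
The price is that the exo preference at C4 must hold with a methoxy group syn to the two-carbon bridge, and that the ketal is hydrolysed beside the isopropenyl group.

## Further compounds

F1 | step 5 | 3-{[(2E)-3-(2-bromo-3,6-dimethoxyphenyl)prop-2-en-1-yl]oxy}cyclopent-2-en-1-one | O=C1CCC(OC/C=C/c2c(Br)c(OC)ccc2OC)=C1
F2 | step 5 | racemic 2-[1-(2-bromo-3,6-dimethoxyphenyl)prop-2-en-1-yl]cyclopentane-1,3-dione | C=CC(C1C(=O)CCC1=O)c1c(OC)ccc(OC)c1Br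
F3 | step 10 | 2-[(1R)-1-(3-hydroxy-5,5-dimethoxycyclopent-1-en-1-yl)prop-2-en-1-yl]-N,3,6-trimethoxy-N-methylbenzamide | C=C[C@@H](C1=CC(O)CC1(OC)OC)c1c(OC)ccc(OC)c1C(=O)N(C)OC
F4 | step 15 | 1-{5,5-dimethoxy-4-[(9R)-5-(1-ethoxyethenyl)-5-hydroxy-1,4-dimethoxy-7-methyl-6,9-dihydro-5H-benzo[7]annulen-9-yl]cyclopenta-1,3-dien-2-yl}ethan-1-ol | CC(O)C1=CC(OC)(OC)C(=C1)[C@@H]1C=C(C)CC(O)(C(=C)OCC)c2c(OC)ccc(OC)c21
F5 | step 16 | tert-butyldimethylsilyl ether of F4 at the secondary hydroxyl | CC(O[Si](C)(C)C(C)(C)C)C1=CC(OC)(OC)C(=C1)[C@@H]1C=C(C)CC(O)(C(=C)OCC)c2c(OC)ccc(OC)c21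
F6 | step 16 | pentacyclic adduct with 1-(tert-butyldimethylsilyloxy)ethyl on C4, C4=C5 alkene, C7 dimethyl ketal, C11 ketone | CC(O[Si](C)(C)C(C)(C)C)C1=C[C@@]23C(OC)(OC)[C@@H]1CC(=O)[C@@]21CC(C)=C[C@@H]3c2c(OC)ccc(OC)c21
F7 | step 16 | pentacyclic allylic alcohol (1-hydroxyethyl on C4, C7 dimethyl ketal, C11 ketone) | CC(O)C1=C[C@@]23C(OC)(OC)[C@@H]1CC(=O)[C@@]21CC(C)=C[C@@H]3c2c(OC)ccc(OC)c21
F8 | step 19 | C4,C5-dihydro adduct with exo acetyl group and C7 dimethyl ketal | CC(=O)[C@H]1C[C@@]23C(OC)(OC)[C@@H]1CC(=O)[C@@]21CC(C)=C[C@@H]3c2c(OC)ccc(OC)c21
F9 | step 19 | exo isopropenyl compound with C7 dimethyl ketal | C=C(C)[C@H]1C[C@@]23C(OC)(OC)[C@@H]1CC(=O)[C@@]21CC(C)=C[C@@H]3c2c(OC)ccc(OC)c21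
A1 | alternative 1 | bicyclic dione with ethynyl pinacol boronates on C13 and C18 | C=C(C)[C@H]1C[C@@]23C(=O)[C@@H]1CC(=O)[C@@]2(C#CB1OC(C)(C)C(C)(C)O1)CC(C)=C[C@@H]3C#CB1OC(C)(C)C(C)(C)O1
A2 | alternative 1 | ethyne | C#C
A3 | alternative 1 | aryl bis(pinacol boronate) of the complete skeleton | C=C(C)[C@H]1C[C@@]23C(=O)[C@@H]1CC(=O)[C@@]21CC(C)=C[C@@H]3c2c(B4OC(C)(C)C(C)(C)O4)ccc(B5OC(C)(C)C(C)(C)O5)c21
A4 | alternative 2 | 1,3-dibromoindane carrying ring B (C7 dioxolane, C11 ketone) and the silyloxyethyl chain on C6 | CC(C)(C)[Si](C)(C)OCC[C@@]12C3(OCCO3)CCC(=O)C1(Br)c1c(OC)ccc(OC)c1C2Br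
A5 | alternative 2 | 1,1,3,3-tetrabromoacetone | BrC(Br)C(=O)C(Br)Br
A6 | alternative 2 | 2H-indene formed from A4 | CC(C)(C)[Si](C)(C)OCC[C@@]12C3(OCCO3)CCC(=O)C1=C1C(OC)=CC=C(OC)C1=C2
A7 | alternative 2 | bromozinc 1,3-dibromo-2-oxyallyl cation from A5 | Br[CH+]C(O[Zn]Br)=CBr
A8 | alternative 2 | tetracyclic C15 ketone with C7 dioxolane | CC(C)(C)[Si](C)(C)OCC[C@@]23C4(OCCO4)CCC(=O)[C@@]21CC(=O)C[C@@H]3c2c(OC)ccc(OC)c21
A9 | alternative 3 | bicyclic trimethylsilyl enol ether enone with prenyl on C6 | CC(C)=CC[C@]12C=CC(=O)CC1=C(O[Si](C)(C)C)CCC2=O
A10 | alternative 3 | 3,6-dimethoxy-2-(trimethylsilyl)phenyl trifluoromethanesulfonate | COc1ccc(OC)c(OS(=O)(=O)C(F)(F)F)c1[Si](C)(C)C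
A11 | alternative 3 | 3,6-dimethoxybenzyne | COC1=CC=C(OC)C#C1
A12 | alternative 3 | tetracyclic triketone lacking ring A and the C15 methyl alkene | CC(C)=CC[C@@]23C(=O)CCC(=O)[C@@]21CC(=O)C[C@@H]3c2c(OC)ccc(OC)c21
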